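Numbering: ring C1 (C=O), C2=C3, C4 (OAc), C5 (tertiary OH); C1′ is the acetoxy carbon of the pentadecyl chain. Enabling feature: C4 and C5 of the five-membered ring carry vicinal trans oxygens next to the C1 carbonyl, and C5 also holds the C1′ carbinol. This is the oxidised C4=C5 alkene of a 2-(1-hydroxyalkyl)cyclopent-2-enone whose own hydroxyl is allylic to that alkene.
Cuts, in order: C2=C3 (back to the saturated ketone); the acetyl–oxygen ester bonds; C4–O (back to a C4–C5 oxirane opened by the C1′ acetate); both oxirane C–O bonds (back to the enone alkene); C5–C1′ (Morita–Baylis–Hillman) to 1 and 2.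
Forward: the carbocycle is bought and the chain is joined to it in step 1. The oxirane ring closes in step 3. In step 5 it is exchanged for a transient 1,3-dioxan-2-ylium ring, which is then hydrolysed. The enone is restored last.
Stereochemistry: C1′ (S) comes from a lipase resolution. C5 (S) and the oxirane configuration at C4 come from C1′ by hydroxyl-directed oxygen delivery, reinforced by matched L-(+)-DIPT. The final C4 (R) arises by inversion when the acetate attacks anti to the oxirane oxygen, which places O4 trans to O5.

Key step: step 3

Assumption: in step 2 the lipase is taken to obey the empirical size rule for secondary alcohols, with the α-branched cyclopentenonyl group as the large and the unbranched chain as the medium substituent, so that the (R)-alcohol is the one acylated.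

Step 1
Reactants: 1 cyclopent-2-en-1-one; 2 pentadecanal
Product: 3 (±)-2-(1-hydroxypentadecyl)cyclopent-2-en-1-one
Conditions: PBu3 (20 mol %), (±)-BINOL (10 mol %), THF, rt
Reagents that add atoms: none
Why: Morita–Baylis–Hillman reaction in which the phosphine adds to the β-carbon of 1, the resulting enolate attacks the phenol-activated aldehyde through its α-carbon, and proton transfer with loss of the phosphine restores the enone; the carbinol centre is formed racemic.

Step 2
Reactants: 3 (±)-2-(1-hydroxypentadecyl)cyclopent-2-en-1-one
Product: 4 2-[(1S)-1-hydroxypentadecyl]cyclopent-2-en-1-one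
Conditions: Burkholderia cepacia lipase (Amano PS), vinyl acetate, MTBE, 35 °C, stopped just past half conversion; chromatography
Reagents that add atoms: none
Why: Acylative kinetic resolution with an irreversible enol ester donor, in which the Kazlauskas size rule predicts that the (R)-carbinol is acetylated and removed while the (S)-carbinol is recovered, and running past half conversion favours the optical purity of the recovered alcohol.

Step 3
Reactants: 4 2-[(1S)-1-hydroxypentadecyl]cyclopent-2-en-1-one
Product: 5 (1S,5S)-1-[(1S)-1-hydroxypentadecyl]-6-oxabicyclo[3.1.0]hexan-2-one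
Conditions: Ti(OiPr)4 (1.1 equiv), L-(+)-DIPT (1.3 equiv), TBHP (2 equiv, decane), 4 Å MS, CH2Cl2, −20 °C; aq. tartaric acid work-up
Reagents that add atoms: tert-butyl hydroperoxide, CC(C)(C)OO
Why: Alcohol 4 and TBHP replace isopropoxide ligands on the complex formed from Ti(OiPr)4 and L-(+)-DIPT, and the metal-bound peroxide passes its activated oxygen to the C4=C5 alkene held on the same metal centre, forming the C4–O and C5–O bonds on one face and releasing tert-butoxide. The closest known reaction type is the Sharpless-type titanium alkoxide/TBHP epoxidation of allylic alcohols, which has been extended to acyclic Baylis–Hillman hydroxy enones. The oxirane closes by suprafacial [2+1] oxygen transfer (or, should the peroxide first add to C4, by 3-exo-tet attack of C5 on the O–O bond), and on a five-membered ring it can only be cis-fused. C5 and C4 are both controlled by C1′: in the reactive rotamer C1′–H lies beside the C1 carbonyl carbon to minimise A(1,2) strain, the tetradecyl chain points to the far face, and the titanium-bound oxygen sits over the face that leads to the (1S,5S) epoxide, erythro to the (S)-carbinol. L-(+)-DIPT is the matched ligand for an (S)-allylic alcohol, so reagent and substrate control add up, and any (R)-alcohol left from step 2 should react slowly and be separated. The step needs facial selectivity and enough reactivity from an electron-poor alkene: C4 carries only hydrogen cis to C1′, so no A(1,3) strain opposes the favoured rotamer, intramolecular delivery with a full equivalent of Ti(OiPr)4 offsets the low nucleophilicity, and the ketone is inert to TBHP under these conditions.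

Step 4
Reactants: 5 (1S,5S)-1-[(1S)-1-hydroxypentadecyl]-6-oxabicyclo[3.1.0]hexan-2-one
Product: 6 (1S)-1-[(1R,5S)-2-oxo-6-oxabicyclo[3.1.0]hexan-1-yl]pentadecyl acetate
Conditions: Ac2O, pyridine, DMAP (cat.), CH2Cl2, 0 °C
Reagents that add atoms: acetic anhydride, CC(=O)OC(C)=O
Why: DMAP-catalysed O-acetylation of a secondary alcohol, in which the amine bases are too weak to trigger a Payne shift and no stereocentre is touched (the bridgehead descriptor changes only because the CIP ranking changes).

Step 5
Reactants: 6 (1S)-1-[(1R,5S)-2-oxo-6-oxabicyclo[3.1.0]hexan-1-yl]pentadecyl acetate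
Product: 9 (1R,2S)-2-hydroxy-2-[(1S)-1-hydroxypentadecyl]-3-oxocyclopentyl acetate, via acetoxonium zwitterion 7 (not isolated), via cyclic hemiorthoacetate 8 (not isolated)
Conditions: BF3·OEt2 (1.2 equiv), CH2Cl2, −78 to −20 °C; then H2O–THF, 0 °C
Reagents that add atoms: water, O
Why: Lewis acid epoxide opening with neighbouring-group participation, in which BF3 on the oxirane oxygen weakens the C4–O bond (C5 is quaternary and deactivated by the adjacent carbonyl), the C1′ acetate carbonyl attacks C4 anti to the oxirane oxygen with inversion to give the cis-fused six-membered cation 7 (a trans-fused ortho ester cannot form, so 7 persists until the quench), water adds to give 8, and 8 collapses to the monoacetate; acetyl scrambling between O4 and O1′ is harmless because step 6 esterifies whichever secondary hydroxyl is free.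

Step 6
Reactants: 9 (1R,2S)-2-hydroxy-2-[(1S)-1-hydroxypentadecyl]-3-oxocyclopentyl acetate
Product: 10 (1R,2S)-2-[(1S)-1-acetoxypentadecyl]-2-hydroxy-3-oxocyclopentyl acetate
Conditions: Ac2O, pyridine, DMAP (5 mol %), CH2Cl2, 0 °C to rt
Reagents that add atoms: acetic anhydride, CC(=O)OC(C)=O
Why: Selective esterification, in which the free secondary hydroxyl is acetylated while the tertiary C5 hydroxyl, flanked by the ketone and two acyloxy-bearing carbons, is too hindered to react, and the C4 acetate cannot be eliminated because C5 carries no hydrogen.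

Step 7
Reactants: 10 (1R,2S)-2-[(1S)-1-acetoxypentadecyl]-2-hydroxy-3-oxocyclopentyl acetate
Product: 11 (1R,2S)-2-[(1S)-1-acetoxypentadecyl]-2,3-bis(trimethylsilyloxy)cyclopent-3-en-1-yl acetate
Conditions: TMSOTf (3 equiv), Et3N (5 equiv), CH2Cl2, 0 °C
Reagents that add atoms: trimethylsilyl trifluoromethanesulfonate, C[Si](C)(C)OS(=O)(=O)C(F)(F)F
Why: Soft enolisation with a silyl triflate and an amine, in which only C2 bears α-hydrogens and so a single enol silane can form, the tertiary hydroxyl is capped as its trimethylsilyl ether in the same operation, and the acetates and all three stereocentres are untouched.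

Step 8
Reactants: 11 (1R,2S)-2-[(1S)-1-acetoxypentadecyl]-2,3-bis(trimethylsilyloxy)cyclopent-3-en-1-yl acetate
Product: 13 (1R,5S)-5-[(1S)-1-acetoxypentadecyl]-5-hydroxy-4-oxocyclopent-2-en-1-yl acetate, via silyl ether enone 12 (not isolated)
Conditions: Pd(OAc)2 (1.1 equiv), MeCN, rt; then 1 M aq. HCl, THF, 0 °C
Reagents that add atoms: none
Why: Saegusa–Ito oxidation, in which the enol silane hands C2 to divalent palladium, β-hydride elimination from C3 gives the C2=C3 enone 12 and zerovalent palladium, and brief aqueous acid then cleaves the labile tertiary trimethylsilyl ether without disturbing the acetates or the stereocentres.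

Compound list
1 | cyclopent-2-en-1-one | O=C1CCC=C1 | starting material
2 | pentadecanal | CCCCCCCCCCCCCCC=O | starting material
3 | (±)-2-(1-hydroxypentadecyl)cyclopent-2-en-1-one | CCCCCCCCCCCCCCC(O)C1=CCCC1=O | intermediate
4 | 2-[(1S)-1-hydroxypentadecyl]cyclopent-2-en-1-one | CCCCCCCCCCCCCC[C@H](O)C1=CCCC1=O | intermediate
5 | (1S,5S)-1-[(1S)-1-hydroxypentadecyl]-6-oxabicyclo[3.1.0]hexan-2-one | CCCCCCCCCCCCCC[C@H](O)[C@@]1(O2)C(=O)CC[C@@H]12 | intermediate
6 | (1S)-1-[(1R,5S)-2-oxo-6-oxabicyclo[3.1.0]hexan-1-yl]pentadecyl acetate (same spatial arrangement as 5) | CCCCCCCCCCCCCC[C@H](OC(C)=O)[C@@]1(O2)C(=O)CC[C@@H]12 | intermediate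
7 | acetoxonium zwitterion: 2-methyl-1,3-dioxan-2-ylium ring spanning O4 and O1′, cis-fused to the cyclopentanone at C4–C5, tetradecyl on (S)-C1′, C5–O–BF3(−) on the opposite ring face | CCCCCCCCCCCCCC[C@H](O2)[C@@]1(O[B-](F)(F)F)C(=O)CC[C@H]1[O+]=C2C | intermediate
8 | cyclic hemiorthoacetate: 2-hydroxy-2-methyl-1,3-dioxane spanning O4 and O1′, free C5–OH, C4, C5 and C1′ configured as in 9, ortho carbon unassigned | CCCCCCCCCCCCCC[C@H](O2)[C@@]1(O)C(=O)CC[C@H]1OC2(C)O | intermediate
9 | (1R,2S)-2-hydroxy-2-[(1S)-1-hydroxypentadecyl]-3-oxocyclopentyl acetate | CCCCCCCCCCCCCC[C@H](O)[C@@]1(O)C(=O)CC[C@H]1OC(C)=O | intermediate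
10 | (1R,2S)-2-[(1S)-1-acetoxypentadecyl]-2-hydroxy-3-oxocyclopentyl acetate | CCCCCCCCCCCCCC[C@H](OC(C)=O)[C@@]1(O)C(=O)CC[C@H]1OC(C)=O | intermediate
11 | (1R,2S)-2-[(1S)-1-acetoxypentadecyl]-2,3-bis(trimethylsilyloxy)cyclopent-3-en-1-yl acetate | CCCCCCCCCCCCCC[C@H](OC(C)=O)[C@@]1(O[Si](C)(C)C)C(O[Si](C)(C)C)=CC[C@H]1OC(C)=O | intermediate
12 | (1R,5S)-5-[(1S)-1-acetoxypentadecyl]-4-oxo-5-(trimethylsilyloxy)cyclopent-2-en-1-yl acetate | CCCCCCCCCCCCCC[C@H](OC(C)=O)[C@@]1(O[Si](C)(C)C)C(=O)C=C[C@H]1OC(C)=O | intermediate
13 | (1R,5S)-5-[(1S)-1-acetoxypentadecyl]-5-hydroxy-4-oxocyclopent-2-en-1-yl acetate | CCCCCCCCCCCCCC[C@H](OC(C)=O)[C@@]1(O)C(=O)C=C[C@H]1OC(C)=O | target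

Total step count: 8
Longest linear sequence: 8 steps (1 or 2 to 13)

Steps most likely to fail

Step 5. Three processes may outrun the acetate relay: a Lewis-acid-induced 1,2-acyl or alkyl shift of the epoxy ketone, capture of the opening oxirane by fluoride, and participation at C5 instead of C4. The fallback drops the intramolecular relay in favour of intermolecular acid-catalysed hydration. It sets out from 5 and comes back at 10. Treatment of 5 with catalytic HClO4 in THF–H2O (rt to 40 °C) should let water attack C4 anti to the protonated oxirane. This gives (2S,3R)-2,3-dihydroxy-2-[(1S)-1-hydroxypentadecyl]cyclopentan-1-one F1 with the same trans O4/O5 relationship. Ac2O and pyridine with catalytic DMAP then esterify both secondary hydroxyls, leave the tertiary one free, and deliver 10.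

Step 2. Acyl transfer may be very slow, or enantiomer discrimination poor, because both carbinol substituents are large for the enzyme pockets. The fallback replaces the enzymatic acylation by an oxidative kinetic resolution merged with the epoxidation. It sets out from 3 and comes back at 5. Racemic 3 is treated with Ti(OiPr)4, L-(+)-DIPT and about half an equivalent of TBHP (4 Å MS, CH2Cl2, −20 °C). The matched (S)-enantiomer should be epoxidised preferentially to 5, while the mismatched (R)-enantiomer stays unchanged and is separated by chromatography. No new compound arises on this path (entry F0).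

Step 8. The zerovalent palladium set free may ionise the newly formed allylic C4 acetate, or the enol silane may be protodesilylated back to the ketone. The fallback avoids palladium by selenoxide syn-elimination. It sets out from 11 and comes back at 12. PhSeCl in CH2Cl2 at −78 °C should selenenylate C2 of the enol silane. The product is (1R,2S)-2-[(1S)-1-acetoxypentadecyl]-3-oxo-4-(phenylselanyl)-2-(trimethylsilyloxy)cyclopentyl acetate F2, whose selenium-bearing carbon may have either configuration. Oxidation with aqueous H2O2 and pyridine in CH2Cl2 at 0 °C gives (1R,2S)-2-[(1S)-1-acetoxypentadecyl]-4-(benzeneseleninyl)-3-oxo-2-(trimethylsilyloxy)cyclopentyl acetate F3. F3 eliminates towards the only β-hydrogens, those at C3, to give 12. The acid desilylation of step 8 then completes the route.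

Further compounds
F0 | step 2 | none | none
F1 | step 5 | (2S,3R)-2,3-dihydroxy-2-[(1S)-1-hydroxypentadecyl]cyclopentan-1-one | CCCCCCCCCCCCCC[C@H](O)[C@@]1(O)C(=O)CC[C@H]1O
F2 | step 8 | (1R,2S)-2-[(1S)-1-acetoxypentadecyl]-3-oxo-4-(phenylselanyl)-2-(trimethylsilyloxy)cyclopentyl acetate | CCCCCCCCCCCCCC[C@H](OC(C)=O)[C@@]1(O[Si](C)(C)C)C(=O)C([Se]c2ccccc2)C[C@H]1OC(C)=O
F3 | step 8 | (1R,2S)-2-[(1S)-1-acetoxypentadecyl]-4-(benzeneseleninyl)-3-oxo-2-(trimethylsilyloxy)cyclopentyl acetate | CCCCCCCCCCCCCC[C@H](OC(C)=O)[C@@]1(O[Si](C)(C)C)C(=O)C([Se](=O)c2ccccc2)C[C@H]1OC(C)=O
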